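**Retrosynthetic overview**
1. The central C–C single bond of the (E,E)-diene is cut last: Stille union of an unprotected (E)-alkenylstannane on the oxolane (ring C) with the unprotected 3-[(E)-2-iodoethenyl]isocoumarin (rings A and B).
2. Ring C: the C4–C5 and C3–C2 bonds are made together by a three-component carbonyl ylide [3+2] cycloaddition. The C5–O1–C2 ether triad of the oxolane is a masked carbonyl ylide (C5 from a diazo carbon, C2=O1 from an aldehyde), and the C4H2–C3(O) pair is the C=C of an enone whose acetyl group becomes the C3 oxygen (Baeyer–Villiger, retention).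
3. Temporary groups: an ethyl ester on C5 makes C5 the nucleophilic ylide terminus, so acetyl ends on C3 next to C2; it is later excised by oxidative decarboxylation and hydride reduction of the ring oxocarbenium ion. A silyl alkyne on C2 becomes the vinylstannane.
4. Stereocontrol: endo cycloaddition gives 2,3-cis; lipase hydrolysis of the racemic acetate gives the absolute configuration; inside-attack hydride on the oxocarbenium ion puts the 5-methyl trans to the 2- and 3-substituents.
5. Ring order: ring C (step 2); ring B lactone on the chlorinated orsellinate ring A (step 13); the fragments are joined last (step 17).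

Key step: step 2

Remark on the chemistry: 6 and 7 are racemates (the enantiomer drawn is the one carried on after step 4); the ester-bearing quaternary carbon of 6–10 and the ketal carbon of 11 carry no descriptor because this centre is planarised in step 8.

Step 1
Reactants: 1 ethyl 2-methyl-3-oxobutanoate
Product: 2 ethyl 2-diazopropanoate
Conditions: p-ABSA, DBU, MeCN, 0 °C to rt
Reagents that add atoms: 4-acetamidobenzenesulfonyl azide (p-ABSA), CC(=O)Nc1ccc(cc1)S(=O)(=O)N=[N+]=[N-]
Why: Regitz deacylative diazo transfer: the enolate of the 2-substituted acetoacetate attacks the sulfonyl azide and the adduct collapses with transfer of the acetyl group to the sulfonamide nitrogen, which should leave the α-alkyl-α-diazoester.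

Step 2
Reactants: 2 ethyl 2-diazopropanoate; 3 3-[tri(propan-2-yl)silyl]prop-2-ynal; 4 but-3-en-2-one
Product: 6 racemic ethyl (4RS,5SR)-4-acetyl-2-methyl-5-{[tri(propan-2-yl)silyl]ethynyl}oxolane-2-carboxylate, via carbonyl ylide 5 (not isolated)
Conditions: Rh2(OPiv)4 (1 mol%), CH2Cl2, −78 °C; 2 and 3 added slowly to 4 (5 equiv)
Reagents that add atoms: none
Why: Rh2(OPiv)4 should turn 2 into an electrophilic rhodium carbenoid (bulky pivalate ligands and −78 °C suppress β-hydride migration), the carbonyl oxygen of 3 attacks it, and loss of the metal gives the carbonyl ylide 5, which adds to enone 4; the closest known reaction type is the three-component cycloaddition of α-alkyl-α-diazoesters, aldehydes and electron-poor alkenes under this catalyst. The oxolane ring is closed by a concerted, asynchronous suprafacial [π4s+π2s] 1,3-dipolar cycloaddition. The ester-bearing, carbanion-like terminus (future C5) should bond to the β-carbon of the enone (future C4) and the oxocarbenium-like aldehyde carbon (future C2) to the α-carbon (future C3), which puts the acetyl group next to C2. The cis relationship of acetyl and alkynyl should come from endo approach of the acetyl group to an ylide whose alkynyl group sits in the outside (E) position; the quaternary ester carbon may form as either epimer without consequence. The step needs chemoselectivity (ylide formation at the aldehyde and not at the enone carbonyl, cycloaddition before epoxide closure or capture by a second aldehyde), which slow addition into excess 4 should secure, and regioselectivity, which the ester on the carbene carbon should secure. The product is racemic and the enantiomers are separated in step 4.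

Step 3
Reactants: 6 racemic ethyl (4RS,5SR)-4-acetyl-2-methyl-5-{[tri(propan-2-yl)silyl]ethynyl}oxolane-2-carboxylate
Product: 7 racemic ethyl (4RS,5RS)-4-(acetyloxy)-2-methyl-5-{[tri(propan-2-yl)silyl]ethynyl}oxolane-2-carboxylate
Conditions: mCPBA, CH2Cl2, 0 °C to rt
Reagents that add atoms: 3-chloroperbenzoic acid (mCPBA), OOC(=O)c1cccc(Cl)c1
Why: Baeyer–Villiger oxidation: in the Criegee intermediate the secondary ring carbon should migrate in preference to methyl and with retention, so the acetyl group becomes an acetoxy group of unchanged configuration while alkyne, ester and ether are inert.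

Step 4
Reactants: 7 racemic ethyl (4RS,5RS)-4-(acetyloxy)-2-methyl-5-{[tri(propan-2-yl)silyl]ethynyl}oxolane-2-carboxylate
Product: 8 ethyl (4R,5R)-4-hydroxy-2-methyl-5-{[tri(propan-2-yl)silyl]ethynyl}oxolane-2-carboxylate
Conditions: lipase (immobilised; the panel hit that gives 8), pH 7 phosphate buffer/acetone, 30 °C, stopped near half conversion; chromatography
Reagents that add atoms: none
Why: Enzymatic kinetic resolution by ester hydrolysis: by the empirical size rule for lipases the enantiomers should be told apart through the fit of their carbinol substituents, of which the larger is the alkynyl-bearing ring carbon. A lipase with which the (4R)-acetate reacts faster is picked in a first screen, so the (4R,5R)-alcohol should be separable from the unreacted (4S,5S)-enantiomer of 7; this sets the absolute configuration, and the hindered ethyl ester should not be touched.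

Step 5
Reactants: 8 ethyl (4R,5R)-4-hydroxy-2-methyl-5-{[tri(propan-2-yl)silyl]ethynyl}oxolane-2-carboxylate
Product: 9 ethyl (4R,5R)-4-{[tert-butyl(dimethyl)silyl]oxy}-2-methyl-5-{[tri(propan-2-yl)silyl]ethynyl}oxolane-2-carboxylate
Conditions: TBSOTf, 2,6-lutidine, CH2Cl2, −78 to 0 °C
Reagents that add atoms: tert-butyldimethylsilyl trifluoromethanesulfonate (TBSOTf), CC(C)(C)[Si](C)(C)OS(=O)(=O)C(F)(F)F
Why: Standard silylation of a hindered secondary alcohol; the silyl ether is the non-participating oxygen substituent needed to direct step 8.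

Step 6
Reactants: 9 ethyl (4R,5R)-4-{[tert-butyl(dimethyl)silyl]oxy}-2-methyl-5-{[tri(propan-2-yl)silyl]ethynyl}oxolane-2-carboxylate
Product: 10 (4R,5R)-4-{[tert-butyl(dimethyl)silyl]oxy}-2-methyl-5-{[tri(propan-2-yl)silyl]ethynyl}oxolane-2-carboxylic acid
Conditions: LiOH·H2O, THF/EtOH/H2O, 40 °C; then dilute HCl to pH 3 at 0 °C
Reagents that add atoms: lithium hydroxide, [Li+].[OH-]
Why: Saponification of the ester by acyl–oxygen cleavage; the secondary silyl ether and the triisopropylsilyl alkyne should tolerate hydroxide.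

Step 7
Reactants: 10 (4R,5R)-4-{[tert-butyl(dimethyl)silyl]oxy}-2-methyl-5-{[tri(propan-2-yl)silyl]ethynyl}oxolane-2-carboxylic acid
Product: 11 (4R,5R)-4-{[tert-butyl(dimethyl)silyl]oxy}-2-methyl-5-{[tri(propan-2-yl)silyl]ethynyl}oxolan-2-yl acetate
Conditions: Pb(OAc)4, pyridine, THF, rt
Reagents that add atoms: lead tetraacetate, CC(=O)O[Pb](OC(C)=O)(OC(C)=O)OC(C)=O
Why: Kochi-type oxidative decarboxylation: the α-alkoxy acid should lose CO2 through its lead carboxylate and the oxygen-stabilised radical is oxidised and captured as acetate, turning the temporary carboxyl group into an ionisable ketal leaving group.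

Step 8
Reactants: 11 (4R,5R)-4-{[tert-butyl(dimethyl)silyl]oxy}-2-methyl-5-{[tri(propan-2-yl)silyl]ethynyl}oxolan-2-yl acetate
Product: 13 tert-butyl(dimethyl){[(2R,3R,5R)-5-methyl-2-{[tri(propan-2-yl)silyl]ethynyl}oxolan-3-yl]oxy}silane, via oxolanyl oxocarbenium ion 12 (not isolated)
Conditions: Et3SiH, BF3·OEt2, CH2Cl2, −78 °C
Reagents that add atoms: none
Why: Ionic hydrogenation of a cyclic ketal as in C-glycoside synthesis: BF3·OEt2 ionises both epimers of 11 to the same oxocarbenium ion 12, and hydride should add by inside attack on the envelope that holds the C3 silyloxy group pseudoaxial and the C2 alkynyl group pseudoequatorial, that is cis to the silyloxy group, which leaves the C5 methyl trans to both other substituents.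

Step 9
Reactants: 13 tert-butyl(dimethyl){[(2R,3R,5R)-5-methyl-2-{[tri(propan-2-yl)silyl]ethynyl}oxolan-3-yl]oxy}silane
Product: 14 (2R,3R,5R)-2-ethynyl-5-methyloxolan-3-ol
Conditions: TBAF, THF, 0 °C to rt
Reagents that add atoms: none
Why: Fluoride-mediated desilylation should cleave the O–Si and the C(sp)–Si bond in one operation; the small alkynol is volatile and is best used directly.

Step 10
Reactants: 14 (2R,3R,5R)-2-ethynyl-5-methyloxolan-3-ol
Product: 15 (2R,3R,5R)-5-methyl-2-[(E)-2-(tributylstannyl)ethenyl]oxolan-3-ol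
Conditions: Bu3SnH, PdCl2(PPh3)2 (2 mol%), THF, 0 °C
Reagents that add atoms: tributylstannane (Bu3SnH), CCCC[SnH](CCCC)CCCC
Why: Palladium-catalysed syn-hydrostannation of the terminal alkyne: tin should go to the terminal carbon because the propargylic position is branched, giving the (E)-alkenylstannane, and a minor internal regioisomer would be removed by chromatography.

Step 11
Reactants: 16 methyl 2,4-dihydroxy-6-methylbenzoate
Product: 17 methyl 3-chloro-4,6-dihydroxy-2-methylbenzoate
Conditions: SO2Cl2, Et2O, 0 °C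
Reagents that add atoms: sulfuryl chloride, O=S(=O)(Cl)Cl
Why: Electrophilic aromatic chlorination: the position ortho to the 4-hydroxyl, para to the chelated 2-hydroxyl and next to the methyl group is the usual site of monohalogenation of orsellinates; a minor isomer chlorinated between the hydroxyls would be removed by crystallisation.

Step 12
Reactants: 17 methyl 3-chloro-4,6-dihydroxy-2-methylbenzoate
Product: 18 methyl 3-chloro-4,6-dimethoxy-2-methylbenzoate
Conditions: MeI, K2CO3, DMF, 40 °C
Reagents that add atoms: iodomethane, CI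
Why: Williamson O-methylation of both phenols (the chelated one needs the polar solvent and excess reagent); methyl ethers withstand the strong base and the oxidant of the next steps.

Step 13
Reactants: 18 methyl 3-chloro-4,6-dimethoxy-2-methylbenzoate; 19 N-methoxy-N-methylacetamide
Product: 21 5-chloro-6,8-dimethoxy-3-methyl-1H-isochromen-1-one, via keto ester 20 (not isolated)
Conditions: LiN(iPr)2, THF, −78 °C; then 19; NH4Cl work-up; crude 20 with TsOH·H2O (cat.), toluene, reflux
Reagents that add atoms: none
Why: Lateral (benzylic) lithiation of the ortho-toluate, C-acylation by the Weinreb amide (stable tetrahedral intermediate, no over-addition) and acid-catalysed enol-lactonisation (6-exo-trig attack of the enol oxygen on the ester) should close ring B; the chloride has no ortho hydrogen, so no aryne can form.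

Step 14
Reactants: 21 5-chloro-6,8-dimethoxy-3-methyl-1H-isochromen-1-one
Product: 22 5-chloro-6,8-dimethoxy-1-oxo-1H-isochromene-3-carbaldehyde
Conditions: SeO2, 1,4-dioxane, reflux
Reagents that add atoms: selenium dioxide, O=[Se]=O
Why: Riley oxidation: the methyl group on the enol-ether carbon is allylic and should be oxidised (ene reaction, [2,3]-shift) to the conjugated aldehyde, as is known for 3-methylisocoumarins.

Step 15
Reactants: 22 5-chloro-6,8-dimethoxy-1-oxo-1H-isochromene-3-carbaldehyde
Product: 23 5-chloro-3-[(E)-2-iodoethenyl]-6,8-dimethoxy-1H-isochromen-1-one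
Conditions: CHI3, CrCl2, THF, 0 °C to rt
Reagents that add atoms: iodoform, IC(I)I
Why: Takai olefination: the geminal dichromium species from CHI3 and CrCl2 adds to the aldehyde and eliminates to the (E)-vinyl iodide; lactone and aryl chloride are inert to CrCl2.

Step 16
Reactants: 23 5-chloro-3-[(E)-2-iodoethenyl]-6,8-dimethoxy-1H-isochromen-1-one
Product: 24 5-chloro-6,8-dihydroxy-3-[(E)-2-iodoethenyl]-1H-isochromen-1-one
Conditions: BBr3, CH2Cl2, −78 °C to rt; aqueous work-up
Reagents that add atoms: none
Why: Lewis-acid cleavage of both aryl methyl ethers (the peri one fastest, by chelation to the lactone carbonyl); lactone, vinyl iodide and aryl chloride should survive, and deprotecting here means no deprotection is needed on the sensitive dienyl oxolane.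

Step 17
Reactants: 15 (2R,3R,5R)-5-methyl-2-[(E)-2-(tributylstannyl)ethenyl]oxolan-3-ol; 24 5-chloro-6,8-dihydroxy-3-[(E)-2-iodoethenyl]-1H-isochromen-1-one
Product: 25 5-chloro-6,8-dihydroxy-3-[(1E,3E)-4-[(2R,3R,5R)-3-hydroxy-5-methyloxolan-2-yl]buta-1,3-dien-1-yl]-1H-isochromen-1-one
Conditions: Pd2(dba)3 (5 mol%), AsPh3 (20 mol%), NMP, rt, dark
Reagents that add atoms: none
Why: Stille cross-coupling: zerovalent palladium inserts into the vinyl C–I bond (not into the aryl C–Cl bond at room temperature) and couples with the vinylstannane with retention of both alkene geometries under neutral conditions that tolerate the free alcohol and phenols, which should give the (E,E)-diene of the target.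

**Compound list**
1 | ethyl 2-methyl-3-oxobutanoate | CCOC(=O)C(C)C(C)=O | starting material
2 | ethyl 2-diazopropanoate | CCOC(=O)C(C)=[N+]=[N-] | intermediate
3 | 3-[tri(propan-2-yl)silyl]prop-2-ynal | O=CC#C[Si](C(C)C)(C(C)C)C(C)C | starting material
4 | but-3-en-2-one (methyl vinyl ketone) | CC(=O)C=C | starting material
5 | carbonyl ylide from 2 and 3 (ester-stabilised carbanion carbon bonded to the oxonium oxygen of the ynal; not isolated) | CCOC(=O)[C-](C)[O+]=CC#C[Si](C(C)C)(C(C)C)C(C)C | intermediate
6 | racemic ethyl (4RS,5SR)-4-acetyl-2-methyl-5-{[tri(propan-2-yl)silyl]ethynyl}oxolane-2-carboxylate (acetyl and alkynyl cis; C2 open) | CCOC(=O)C1(C)C[C@@H](C(C)=O)[C@@H](C#C[Si](C(C)C)(C(C)C)C(C)C)O1 | intermediate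
7 | racemic ethyl (4RS,5RS)-4-(acetyloxy)-2-methyl-5-{[tri(propan-2-yl)silyl]ethynyl}oxolane-2-carboxylate (acetoxy and alkynyl cis; C2 open) | CCOC(=O)C1(C)C[C@@H](OC(C)=O)[C@@H](C#C[Si](C(C)C)(C(C)C)C(C)C)O1 | intermediate
8 | ethyl (4R,5R)-4-hydroxy-2-methyl-5-{[tri(propan-2-yl)silyl]ethynyl}oxolane-2-carboxylate (C2 open) | CCOC(=O)C1(C)C[C@@H](O)[C@@H](C#C[Si](C(C)C)(C(C)C)C(C)C)O1 | intermediate
9 | ethyl (4R,5R)-4-{[tert-butyl(dimethyl)silyl]oxy}-2-methyl-5-{[tri(propan-2-yl)silyl]ethynyl}oxolane-2-carboxylate (C2 open) | CCOC(=O)C1(C)C[C@@H](O[Si](C)(C)C(C)(C)C)[C@@H](C#C[Si](C(C)C)(C(C)C)C(C)C)O1 | intermediate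
10 | (4R,5R)-4-{[tert-butyl(dimethyl)silyl]oxy}-2-methyl-5-{[tri(propan-2-yl)silyl]ethynyl}oxolane-2-carboxylic acid (C2 open) | OC(=O)C1(C)C[C@@H](O[Si](C)(C)C(C)(C)C)[C@@H](C#C[Si](C(C)C)(C(C)C)C(C)C)O1 | intermediate
11 | (4R,5R)-4-{[tert-butyl(dimethyl)silyl]oxy}-2-methyl-5-{[tri(propan-2-yl)silyl]ethynyl}oxolan-2-yl acetate (both epimers at C2) | CC(=O)OC1(C)C[C@@H](O[Si](C)(C)C(C)(C)C)[C@@H](C#C[Si](C(C)C)(C(C)C)C(C)C)O1 | intermediate
12 | (2R,3R)-3-{[tert-butyl(dimethyl)silyl]oxy}-5-methyl-2-{[tri(propan-2-yl)silyl]ethynyl}-3,4-dihydro-2H-furan-1-ium (oxocarbenium ion; not isolated) | CC1=[O+][C@H](C#C[Si](C(C)C)(C(C)C)C(C)C)[C@H](O[Si](C)(C)C(C)(C)C)C1 | intermediate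
13 | tert-butyl(dimethyl){[(2R,3R,5R)-5-methyl-2-{[tri(propan-2-yl)silyl]ethynyl}oxolan-3-yl]oxy}silane | C[C@@H]1C[C@@H](O[Si](C)(C)C(C)(C)C)[C@@H](C#C[Si](C(C)C)(C(C)C)C(C)C)O1 | intermediate
14 | (2R,3R,5R)-2-ethynyl-5-methyloxolan-3-ol | C[C@@H]1C[C@@H](O)[C@@H](C#C)O1 | intermediate
15 | (2R,3R,5R)-5-methyl-2-[(E)-2-(tributylstannyl)ethenyl]oxolan-3-ol | C[C@@H]1C[C@@H](O)[C@@H](/C=C/[Sn](CCCC)(CCCC)CCCC)O1 | intermediate
16 | methyl 2,4-dihydroxy-6-methylbenzoate (methyl orsellinate) | COC(=O)c1c(C)cc(O)cc1O | starting material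
17 | methyl 3-chloro-4,6-dihydroxy-2-methylbenzoate | COC(=O)c1c(C)c(Cl)c(O)cc1O | intermediate
18 | methyl 3-chloro-4,6-dimethoxy-2-methylbenzoate | COC(=O)c1c(C)c(Cl)c(OC)cc1OC | intermediate
19 | N-methoxy-N-methylacetamide | CC(=O)N(C)OC | starting material
20 | methyl 3-chloro-4,6-dimethoxy-2-(2-oxopropyl)benzoate (not isolated) | COC(=O)c1c(CC(C)=O)c(Cl)c(OC)cc1OC | intermediate
21 | 5-chloro-6,8-dimethoxy-3-methyl-1H-isochromen-1-one | Cc1cc2c(Cl)c(OC)cc(OC)c2c(=O)o1 | intermediate
22 | 5-chloro-6,8-dimethoxy-1-oxo-1H-isochromene-3-carbaldehyde | O=Cc1cc2c(Cl)c(OC)cc(OC)c2c(=O)o1 | intermediate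
23 | 5-chloro-3-[(E)-2-iodoethenyl]-6,8-dimethoxy-1H-isochromen-1-one | I/C=C/c1cc2c(Cl)c(OC)cc(OC)c2c(=O)o1 | intermediate
24 | 5-chloro-6,8-dihydroxy-3-[(E)-2-iodoethenyl]-1H-isochromen-1-one | I/C=C/c1cc2c(Cl)c(O)cc(O)c2c(=O)o1 | intermediate
25 | 5-chloro-6,8-dihydroxy-3-[(1E,3E)-4-[(2R,3R,5R)-3-hydroxy-5-methyloxolan-2-yl]buta-1,3-dien-1-yl]-1H-isochromen-1-one | C[C@@H]1C[C@@H](O)[C@@H](/C=C/C=C/c2cc3c(Cl)c(O)cc(O)c3c(=O)o2)O1 | target

**Step count and risks**
Total step count: 17. Longest linear sequence: 11 (steps 1–10, then step 17); the isocoumarin branch (steps 11–16) runs in parallel.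

Steps most likely to fail:

Step 2. The ylide may be diverted before it meets the enone (closure to the epoxide, capture by a second aldehyde molecule, ylide formation at the enone carbonyl), or the enone may add exo and give the 2,3-trans relationship. Fallback, from 3 back to 6, by a Prins cyclisation–pinacol rearrangement that forms the same two ring bonds. Addition of 1-ethoxyvinyllithium (ethyl vinyl ether, t-BuLi, THF, −78 °C) to 3 should give 2-ethoxy-5-[tri(propan-2-yl)silyl]pent-1-en-4-yn-3-ol F1. Dilute HCl should hydrolyse it to 3-hydroxy-5-[tri(propan-2-yl)silyl]pent-4-yn-2-one F2. Vinylmagnesium bromide (excess, THF, −78 °C) should give 4-methyl-1-[tri(propan-2-yl)silyl]hex-5-en-1-yne-3,4-diol F3, whose diastereomer ratio does not matter. Ketalisation with ethyl pyruvate (TsOH cat., benzene, water removal) should give ethyl 2,4-dimethyl-5-{[tri(propan-2-yl)silyl]ethynyl}-4-vinyl-1,3-dioxolane-2-carboxylate F4. SnCl4 (CH2Cl2, −78 to −20 °C) should then open the ketal to the oxocarbenium ion, which cyclises onto the vinyl group; the suprafacial 1,2-shift of the propargylic carbon places acetyl and alkynyl cis and returns the route to racemic 6.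

Step 4. The enzyme may discriminate poorly between the enantiomers or turn over the hindered acetate too slowly. Fallback, from 7 back to 8, by classical resolution through covalent diastereomers. Ethanolysis of 7 (K2CO3, EtOH) should give racemic ethyl (4RS,5RS)-4-hydroxy-2-methyl-5-{[tri(propan-2-yl)silyl]ethynyl}oxolane-2-carboxylate F5. Esterification with (S)-2-methoxy-2-phenylacetic acid (DCC, DMAP, CH2Cl2, 0 °C) and chromatographic separation of the diastereomers should give ethyl (4R,5R)-4-{[(2S)-2-methoxy-2-phenylacetyl]oxy}-2-methyl-5-{[tri(propan-2-yl)silyl]ethynyl}oxolane-2-carboxylate F6. Ethanolysis (K2CO3, EtOH) then returns to 8.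

Step 17. The acidic phenols may protodestannylate the alkenylstannane or slow the transmetalation, so that reduction and homocoupling compete with cross-coupling. Fallback, from 24 (with 15) back to 25, by a protected coupling. Silylation of 24 (TBSCl, imidazole, DMF) should give 6,8-bis{[tert-butyl(dimethyl)silyl]oxy}-5-chloro-3-[(E)-2-iodoethenyl]-1H-isochromen-1-one F7. Stille coupling with 15 under the same palladium catalysis should give 6,8-bis{[tert-butyl(dimethyl)silyl]oxy}-5-chloro-3-[(1E,3E)-4-[(2R,3R,5R)-3-hydroxy-5-methyloxolan-2-yl]buta-1,3-dien-1-yl]-1H-isochromen-1-one F8. HF·pyridine (THF/pyridine, 0 °C) should then release 25.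

Further compounds
F1 | step 2 | 2-ethoxy-5-[tri(propan-2-yl)silyl]pent-1-en-4-yn-3-ol (racemic) | CCOC(=C)C(O)C#C[Si](C(C)C)(C(C)C)C(C)C
F2 | step 2 | 3-hydroxy-5-[tri(propan-2-yl)silyl]pent-4-yn-2-one (racemic) | CC(=O)C(O)C#C[Si](C(C)C)(C(C)C)C(C)C
F3 | step 2 | 4-methyl-1-[tri(propan-2-yl)silyl]hex-5-en-1-yne-3,4-diol (racemic, both diastereomers) | CC(O)(C=C)C(O)C#C[Si](C(C)C)(C(C)C)C(C)C
F4 | step 2 | ethyl 2,4-dimethyl-5-{[tri(propan-2-yl)silyl]ethynyl}-4-vinyl-1,3-dioxolane-2-carboxylate (racemic, diastereomer mixture) | CCOC(=O)C1(C)OC(C#C[Si](C(C)C)(C(C)C)C(C)C)C(C)(C=C)O1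
F5 | step 4 | racemic ethyl (4RS,5RS)-4-hydroxy-2-methyl-5-{[tri(propan-2-yl)silyl]ethynyl}oxolane-2-carboxylate (one enantiomer drawn; C2 open) | CCOC(=O)C1(C)C[C@@H](O)[C@@H](C#C[Si](C(C)C)(C(C)C)C(C)C)O1
F6 | step 4 | ethyl (4R,5R)-4-{[(2S)-2-methoxy-2-phenylacetyl]oxy}-2-methyl-5-{[tri(propan-2-yl)silyl]ethynyl}oxolane-2-carboxylate (C2 open) | CCOC(=O)C1(C)C[C@@H](OC(=O)[C@@H](OC)c2ccccc2)[C@@H](C#C[Si](C(C)C)(C(C)C)C(C)C)O1
F7 | step 17 | 6,8-bis{[tert-butyl(dimethyl)silyl]oxy}-5-chloro-3-[(E)-2-iodoethenyl]-1H-isochromen-1-one | I/C=C/c1cc2c(Cl)c(O[Si](C)(C)C(C)(C)C)cc(O[Si](C)(C)C(C)(C)C)c2c(=O)o1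
F8 | step 17 | 6,8-bis{[tert-butyl(dimethyl)silyl]oxy}-5-chloro-3-[(1E,3E)-4-[(2R,3R,5R)-3-hydroxy-5-methyloxolan-2-yl]buta-1,3-dien-1-yl]-1H-isochromen-1-one | C[C@@H]1C[C@@H](O)[C@@H](/C=C/C=C/c2cc3c(Cl)c(O[Si](C)(C)C(C)(C)C)cc(O[Si](C)(C)C(C)(C)C)c3c(=O)o2)O1
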